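**Strategy.** Everything rests on disconnecting the side chain (C1'–C16', counted from ring carbon C5) between C8', its last sp3 carbon, and C9', the terminus of the 9E,11E,13E-triene. A one-pot hydroboration/B-alkyl Suzuki–Miyaura coupling joins the finished (3R,5S)-1,2-dioxolane-3-acetate core to an intact (E,E,E)-iodotriene, so the triene never meets peroxide-forming chemistry. The step exploits that C8' is a primary carbon at the end of an eight-methylene tether on C5 of the dioxolane ring: it is carried through the synthesis as an inert terminal alkene (C7'=C8') and only then turned into a primary alkylborane. Ring carbon C5 is set by Sharpless epoxidation and invertive oxetane perhydrolysis, C3 by addition to a peroxycarbenium ion.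

Key step: step 14

Remark: ring atoms are numbered O1, O2, C3 (acetic acid arm), C4, C5 (side chain); C3 is formed without useful substrate control, so the route assumes that the two C3 epimers of ester 18 can be separated by chromatography.

**Step 1**
Reactants: 1 8-bromooct-1-ene
Product: 2 dec-1-en-9-yne
Conditions: LiC≡CH·H2NCH2CH2NH2 (1.5 equiv), DMSO, 0 °C to rt
Reagents that add atoms: lithium acetylide ethylenediamine complex, [Li+].[C-]#C.NCCN
Why: SN2 alkylation of an acetylide by a primary bromide should be clean in DMSO, and the remote terminal alkene is inert.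

**Step 2**
Reactants: 2 dec-1-en-9-yne
Product: 5 (E)-3-methylundeca-2,10-dien-1-ol, via alkenyldimethylalane 3 (not isolated), via lithium alkenylaluminate 4 (not isolated)
Conditions: AlMe3 (2 equiv), Cp2ZrCl2 (0.2 equiv), CH2Cl2, 0 °C to rt; then n-BuLi, THF, −78 °C; (CH2O)n, −78 °C to rt; aqueous HCl work-up
Reagents that add atoms: trimethylaluminium, C[Al](C)C; formaldehyde (as paraformaldehyde), C=O
Why: Negishi zirconium-catalysed carboalumination adds Me and Al syn across the alkyne with Me on the internal carbon, so hydroxymethylation of the ate complex with retention should give the E-trisubstituted allylic alcohol, while the monosubstituted alkene is not carbometalated under these conditions.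

**Step 3**
Reactants: 5 (E)-3-methylundeca-2,10-dien-1-ol
Product: 6 [(2R,3R)-3-methyl-3-(oct-7-en-1-yl)oxiran-2-yl]methanol
Conditions: Ti(OiPr)4 (10 mol%), D-(−)-diethyl tartrate (12 mol%), anhydrous t-BuOOH (2 equiv), 4 Å MS, CH2Cl2, −20 °C
Reagents that add atoms: tert-butyl hydroperoxide, CC(C)(C)OO
Why: Katsuki–Sharpless asymmetric epoxidation with the D-(−)-tartrate catalyst should deliver oxygen to the face that gives the (2R,3R)-epoxide (mirror image of the geraniol/L-(+)-tartrate outcome), which fixes the tertiary C–O stereocentre; the isolated terminal alkene is not epoxidised.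

**Step 4**
Reactants: 6 [(2R,3R)-3-methyl-3-(oct-7-en-1-yl)oxiran-2-yl]methanol
Product: 7 (3R)-3-methylundec-10-ene-1,3-diol
Conditions: NaAlH2(OCH2CH2OMe)2, THF, 0 °C to rt; aqueous potassium sodium tartrate work-up
Reagents that add atoms: none
Why: hydroxyl-directed reductive opening of a 2,3-epoxy alcohol delivers hydride intramolecularly to C2 and gives the 1,3-diol, leaving the tertiary C–O bond and its configuration untouched.

**Step 5**
Reactants: 7 (3R)-3-methylundec-10-ene-1,3-diol
Product: 8 (3R)-3-hydroxy-3-methylundec-10-enal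
Conditions: TEMPO (10 mol%), PhI(OAc)2 (1.1 equiv), CH2Cl2, rt; used crude
Reagents that add atoms: none
Why: oxoammonium (TEMPO/PhI(OAc)2) oxidation is selective for the primary alcohol, stops at the aldehyde and cannot touch the tertiary alcohol.

**Step 6**
Reactants: 8 (3R)-3-hydroxy-3-methylundec-10-enal
Product: 9 (4R)-4-methyldodec-11-ene-2,4-diol (both C2 epimers)
Conditions: MeMgBr (3 equiv), THF, −78 to 0 °C, inverse addition; aqueous work-up
Reagents that add atoms: methylmagnesium bromide, C[Mg]Br
Why: Grignard addition to the aldehyde (after deprotonation of the tertiary hydroxyl) gives the secondary alcohol, whose configuration is irrelevant because this carbinol is oxidised in step 10.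

**Step 7**
Reactants: 9 (4R)-4-methyldodec-11-ene-2,4-diol
Product: 11 (2R)-2,4-dimethyl-2-(oct-7-en-1-yl)oxetane (both C4 epimers), via secondary mesylate 10 (not isolated)
Conditions: MsCl (1.05 equiv), Et3N, CH2Cl2, −20 °C; crude mesylate, NaH, THF, 0 to 45 °C
Reagents that add atoms: none
Why: chemoselective mesylation of the secondary hydroxyl followed by intramolecular Williamson etherification (4-exo-tet, favoured by the gem-disubstituted carbinol carbon) closes the oxetane without breaking the tertiary C–O bond, so the (R) centre is retained.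

**Step 8**
Reactants: 11 (2R)-2,4-dimethyl-2-(oct-7-en-1-yl)oxetane
Product: 12 (4S)-4-hydroperoxy-4-methyldodec-11-en-2-ol (both C2 epimers)
Conditions: anhydrous H2O2 in Et2O (10 equiv), TMSOTf (0.2 equiv), Et2O, −78 to 0 °C
Reagents that add atoms: hydrogen peroxide, OO
Why: Lewis acid-promoted perhydrolysis of an oxetane, in which the silyl-activated ring oxygen is displaced at the tertiary carbon by H2O2 from the backside (tight ion pair, SN2-like), should install the tertiary hydroperoxide with inversion and so set the future C5 as (S).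

**Step 9**
Reactants: 12 (4S)-4-hydroperoxy-4-methyldodec-11-en-2-ol
Product: 13 (4S)-4-[(2-methoxypropan-2-yl)peroxy]-4-methyldodec-11-en-2-ol
Conditions: 2-methoxypropene (1.2 equiv), PPTS (5 mol%), CH2Cl2, −20 °C; Et3N quench
Reagents that add atoms: 2-methoxypropene, COC(C)=C
Why: acid-catalysed peroxyketal formation, in which the more nucleophilic hydroperoxide (α-effect) should add to the enol ether faster than the secondary alcohol, masks the O–OH group for the oxidation.

**Step 10**
Reactants: 13 (4S)-4-[(2-methoxypropan-2-yl)peroxy]-4-methyldodec-11-en-2-ol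
Product: 14 (4S)-4-[(2-methoxypropan-2-yl)peroxy]-4-methyldodec-11-en-2-one
Conditions: Dess–Martin periodinane (1.3 equiv), NaHCO3 (buffer), CH2Cl2, 0 °C to rt
Reagents that add atoms: none
Why: Dess–Martin oxidation of the secondary alcohol under buffered, non-basic conditions tolerates the peroxyketal and avoids β-elimination of the peroxide from the new β-peroxy ketone.

**Step 11**
Reactants: 14 (4S)-4-[(2-methoxypropan-2-yl)peroxy]-4-methyldodec-11-en-2-one
Product: 17 (5S)-3-methoxy-3,5-dimethyl-5-(oct-7-en-1-yl)-1,2-dioxolane (both C3 epimers), via hydroperoxy ketone 15 (not isolated), via dioxolan-3-ol 16 (not isolated)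
Conditions: TsOH·H2O (5 mol%), MeOH, 4 Å MS, rt
Reagents that add atoms: methanol, CO
Why: acid methanolysis removes the peroxyketal as 2,2-dimethoxypropane, the freed hydroperoxy ketone closes to the five-membered hemiperketal (5-exo-trig addition to the carbonyl), and acid-catalysed exchange gives the methyl peroxyketal without affecting C5.

**Step 12**
Reactants: 17 (5S)-3-methoxy-3,5-dimethyl-5-(oct-7-en-1-yl)-1,2-dioxolane
Product: 18 methyl 2-[(3R,5S)-3,5-dimethyl-5-(oct-7-en-1-yl)-1,2-dioxolan-3-yl]acetate
Conditions: TiCl4 (1.1 equiv), 1-(tert-butyldimethylsilyloxy)-1-methoxyethene (2 equiv), CH2Cl2, −78 °C; chromatographic separation from the (3S,5S) epimer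
Reagents that add atoms: 1-(tert-butyldimethylsilyloxy)-1-methoxyethene, C=C(OC)O[Si](C)(C)C(C)(C)C
Why: Mukaiyama-type addition of the silyl ketene acetal to the peroxycarbenium ion formed by Lewis-acid ionisation of the methoxy group forms the C3–CH2 bond without touching C5, but C3 arises at a planar cation whose faces differ only through the remote C5 methyl versus chain, so both epimers are expected and the (3R,5S) ester (acetate arm cis to the C5 methyl, to be assigned by NOE) is isolated by chromatography.

**Step 13**
Reactants: 19 (2E,4E)-hepta-2,4-dienal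
Product: 20 (1E,3E,5E)-1-iodoocta-1,3,5-triene
Conditions: CrCl2 (6 equiv), CHI3 (2 equiv), THF/dioxane, 0 °C to rt, dark; used at once
Reagents that add atoms: iodoform, IC(I)I
Why: Takai iodo-olefination of the aldehyde through a gem-dichromium species should give the E-alkenyl iodide and leave the existing E,E-diene untouched.

**Step 14**
Reactants: 18 methyl 2-[(3R,5S)-3,5-dimethyl-5-(oct-7-en-1-yl)-1,2-dioxolan-3-yl]acetate; 20 (1E,3E,5E)-1-iodoocta-1,3,5-triene
Product: 22 methyl 2-[(3R,5S)-5-[(9E,11E,13E)-hexadeca-9,11,13-trien-1-yl]-3,5-dimethyl-1,2-dioxolan-3-yl]acetate, via B-alkyl-9-borabicyclononane 21 (not isolated)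
Conditions: 9-BBN-H (1.3 equiv), THF, 0 °C to rt; then 20 (1.2 equiv), PdCl2(dppf) (5 mol%), AsPh3 (5 mol%), Cs2CO3 (3 equiv), DMF/H2O, rt, dark
Reagents that add atoms: none
Why: 9-BBN-H adds syn and anti-Markovnikov to the only alkene of 18 (C7'=C8') and places boron on C8'; base then forms the borate, zerovalent palladium inserts into the C–I bond of 20 with retention of the E geometry, and transmetalation of the primary alkyl group followed by reductive elimination forms the C8'–C9' bond. The closest known reaction type is the hydroboration/B-alkyl Suzuki–Miyaura coupling of terminal alkenes with alkenyl iodides used for late fragment unions. No ring is closed and no stereocentre is created; the three E double bonds are carried over from 20 and the two quaternary ring carbons are untouched. The step needs chemoselectivity for the alkene over the ester and the O–O bond: 9-BBN-H does not reduce esters at rt, and a tetrasubstituted dialkyl peroxide without α-hydrogens is inert to carbonate base and hindered toward insertion of zerovalent palladium. It also needs the coupling to outrun β-hydride elimination and isomerisation of the triene, which the dppf/AsPh3 system at rt and exclusion of light should secure.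

**Step 15**
Reactants: 22 methyl 2-[(3R,5S)-5-[(9E,11E,13E)-hexadeca-9,11,13-trien-1-yl]-3,5-dimethyl-1,2-dioxolan-3-yl]acetate
Product: 23 2-[(3R,5S)-5-[(9E,11E,13E)-hexadeca-9,11,13-trien-1-yl]-3,5-dimethyl-1,2-dioxolan-3-yl]acetic acid
Conditions: LiOH (3 equiv), THF/MeOH/H2O, 0 °C to rt, dark; then 1 M HCl to pH 3
Reagents that add atoms: lithium hydroxide, [Li+].[OH-]
Why: saponification of the methyl ester by acyl–oxygen cleavage should be clean because the tetrasubstituted dioxolane has no α-hydrogen for base-induced (Kornblum–DeLaMare) fragmentation and neither stereocentre can epimerise.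

**Compound list**

1 | 8-bromooct-1-ene | C=CCCCCCCBr | starting material
2 | dec-1-en-9-yne | C=CCCCCCCC#C | intermediate
3 | dimethyl[(E)-2-methyldeca-1,9-dien-1-yl]alane | C[Al](C)/C=C(\C)CCCCCCC=C | intermediate (not isolated)
4 | lithium butyl(dimethyl)[(E)-2-methyldeca-1,9-dien-1-yl]aluminate | [Li+].CCCC[Al-](C)(C)/C=C(\C)CCCCCCC=C | intermediate (not isolated)
5 | (E)-3-methylundeca-2,10-dien-1-ol | OC/C=C(\C)CCCCCCC=C | intermediate
6 | [(2R,3R)-3-methyl-3-(oct-7-en-1-yl)oxiran-2-yl]methanol | OC[C@H]1O[C@]1(C)CCCCCCC=C | intermediate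
7 | (3R)-3-methylundec-10-ene-1,3-diol | OCC[C@](C)(O)CCCCCCC=C | intermediate
8 | (3R)-3-hydroxy-3-methylundec-10-enal | O=CC[C@](C)(O)CCCCCCC=C | intermediate
9 | (4R)-4-methyldodec-11-ene-2,4-diol (both C2 epimers) | CC(O)C[C@](C)(O)CCCCCCC=C | intermediate
10 | (4R)-4-hydroxy-4-methyldodec-11-en-2-yl methanesulfonate (both C2 epimers) | CC(OS(C)(=O)=O)C[C@](C)(O)CCCCCCC=C | intermediate (not isolated)
11 | (2R)-2,4-dimethyl-2-(oct-7-en-1-yl)oxetane (both C4 epimers) | CC1C[C@@](C)(CCCCCCC=C)O1 | intermediate
12 | (4S)-4-hydroperoxy-4-methyldodec-11-en-2-ol (both C2 epimers) | CC(O)C[C@@](C)(OO)CCCCCCC=C | intermediate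
13 | (4S)-4-[(2-methoxypropan-2-yl)peroxy]-4-methyldodec-11-en-2-ol (both C2 epimers) | CC(O)C[C@@](C)(OOC(C)(C)OC)CCCCCCC=C | intermediate
14 | (4S)-4-[(2-methoxypropan-2-yl)peroxy]-4-methyldodec-11-en-2-one | CC(=O)C[C@@](C)(OOC(C)(C)OC)CCCCCCC=C | intermediate
15 | (4S)-4-hydroperoxy-4-methyldodec-11-en-2-one | CC(=O)C[C@@](C)(OO)CCCCCCC=C | intermediate (not isolated)
16 | (5S)-3,5-dimethyl-5-(oct-7-en-1-yl)-1,2-dioxolan-3-ol (both C3 epimers) | CC1(O)C[C@](C)(CCCCCCC=C)OO1 | intermediate (not isolated)
17 | (5S)-3-methoxy-3,5-dimethyl-5-(oct-7-en-1-yl)-1,2-dioxolane (both C3 epimers) | COC1(C)C[C@](C)(CCCCCCC=C)OO1 | intermediate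
18 | methyl 2-[(3R,5S)-3,5-dimethyl-5-(oct-7-en-1-yl)-1,2-dioxolan-3-yl]acetate | C=CCCCCCC[C@@]1(C)C[C@](C)(CC(=O)OC)OO1 | intermediate
19 | (2E,4E)-hepta-2,4-dienal | CC/C=C/C=C/C=O | starting material
20 | (1E,3E,5E)-1-iodoocta-1,3,5-triene | CC/C=C/C=C/C=C/I | intermediate
21 | methyl 2-[(3R,5S)-5-[8-(9-borabicyclo[3.3.1]nonan-9-yl)octyl]-3,5-dimethyl-1,2-dioxolan-3-yl]acetate | C1CCC2CCCC1B2CCCCCCCC[C@@]1(C)C[C@](C)(CC(=O)OC)OO1 | intermediate (not isolated)
22 | methyl 2-[(3R,5S)-5-[(9E,11E,13E)-hexadeca-9,11,13-trien-1-yl]-3,5-dimethyl-1,2-dioxolan-3-yl]acetate | CC/C=C/C=C/C=C/CCCCCCCC[C@@]1(C)C[C@](C)(CC(=O)OC)OO1 | intermediate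
23 | 2-[(3R,5S)-5-[(9E,11E,13E)-hexadeca-9,11,13-trien-1-yl]-3,5-dimethyl-1,2-dioxolan-3-yl]acetic acid | CC/C=C/C=C/C=C/CCCCCCCC[C@@]1(C)C[C@](C)(CC(=O)O)OO1 | target

**Step count.** Total: 15 steps. Longest linear sequence: 14 steps (steps 1–12, 14 and 15); step 13 is a one-step branch to the iodotriene.

**Steps most likely to fail**

Step 14. What may go wrong: reductive cleavage of the O–O bond by the borane or by zerovalent palladium during a slow transmetalation, and isomerisation or homocoupling of the iodotriene under aqueous base. Fallback (borane-free and base-free Negishi manifold): setting out from 18, hydrozirconation of the terminal alkene with Cp2Zr(H)Cl (THF, rt) should give methyl 2-[(3R,5S)-5-{8-[chlorobis(cyclopentadienyl)zirconio]octyl}-3,5-dimethyl-1,2-dioxolan-3-yl]acetate F1. Transmetalation with ZnCl2 gives methyl 2-[(3R,5S)-5-[8-(chlorozincio)octyl]-3,5-dimethyl-1,2-dioxolan-3-yl]acetate F2, and coupling with 20 (PdCl2(dppf), THF, rt, dark) comes back to the route at 22.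

Step 12. What may go wrong: poor facial selectivity at the planar peroxycarbenium ion, so that much of the material ends as the (3S,5S) epimer, and incomplete separation of the epimers. Fallback (C3 formed by conjugate addition instead of cation capture): setting out from ketone 14, Wittig olefination with methyl (triphenylphosphoranylidene)acetate (PhMe, 80 °C; a non-basic ylide, so no β-elimination of the peroxide) should give methyl (5S)-5-[(2-methoxypropan-2-yl)peroxy]-3,5-dimethyltrideca-2,12-dienoate F3 as an E/Z mixture. PPTS in MeOH frees methyl (5S)-5-hydroperoxy-3,5-dimethyltrideca-2,12-dienoate F4, which closes by 5-exo-trig peroxy-Michael addition (Et2NH, CF3CH2OH, rt) and comes back to the route at 18. The E and Z enoates can be cyclised separately, which gives a second handle on the C3 configuration.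

Step 8. What may go wrong: ionisation of the 2,2,4-trisubstituted oxetane to a free tertiary cation (erosion of the C5 configuration, E1 loss of a proton) and competing cleavage of the secondary C–O bond. Fallback (oxetane with a single ionisable C–O bond, methyl group introduced after the peroxide): setting out from diol 7, one-pot n-BuLi/TsCl/n-BuLi (THF, 0 to 60 °C) should give, through (3R)-3-hydroxy-3-methylundec-10-en-1-yl 4-methylbenzenesulfonate F5, the oxetane (2R)-2-methyl-2-(oct-7-en-1-yl)oxetane F6. Perhydrolysis as in step 8 gives (3S)-3-hydroperoxy-3-methylundec-10-en-1-ol F7, and 2-methoxypropene/PPTS gives (3S)-3-[(2-methoxypropan-2-yl)peroxy]-3-methylundec-10-en-1-ol F8. Dess–Martin oxidation gives (3S)-3-[(2-methoxypropan-2-yl)peroxy]-3-methylundec-10-enal F9, and addition of MeMgBr (THF, −78 °C), which should be faster at the aldehyde than at the peroxyketal, comes back to the route at 13.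

**Further compounds**

F1 | step 14 | methyl 2-[(3R,5S)-5-{8-[chlorobis(cyclopentadienyl)zirconio]octyl}-3,5-dimethyl-1,2-dioxolan-3-yl]acetate | Cl[Zr](C1C=CC=C1)(C1C=CC=C1)CCCCCCCC[C@@]1(C)C[C@](C)(CC(=O)OC)OO1
F2 | step 14 | methyl 2-[(3R,5S)-5-[8-(chlorozincio)octyl]-3,5-dimethyl-1,2-dioxolan-3-yl]acetate | Cl[Zn]CCCCCCCC[C@@]1(C)C[C@](C)(CC(=O)OC)OO1
F3 | step 12 | methyl (5S)-5-[(2-methoxypropan-2-yl)peroxy]-3,5-dimethyltrideca-2,12-dienoate (E/Z mixture) | COC(=O)C=C(C)C[C@@](C)(OOC(C)(C)OC)CCCCCCC=C
F4 | step 12 | methyl (5S)-5-hydroperoxy-3,5-dimethyltrideca-2,12-dienoate (E/Z mixture) | COC(=O)C=C(C)C[C@@](C)(OO)CCCCCCC=C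
F5 | step 8 | (3R)-3-hydroxy-3-methylundec-10-en-1-yl 4-methylbenzenesulfonate | Cc1ccc(cc1)S(=O)(=O)OCC[C@](C)(O)CCCCCCC=C
F6 | step 8 | (2R)-2-methyl-2-(oct-7-en-1-yl)oxetane | C[C@@]1(CCCCCCC=C)CCO1
F7 | step 8 | (3S)-3-hydroperoxy-3-methylundec-10-en-1-ol | OCC[C@@](C)(OO)CCCCCCC=C
F8 | step 8 | (3S)-3-[(2-methoxypropan-2-yl)peroxy]-3-methylundec-10-en-1-ol | OCC[C@@](C)(OOC(C)(C)OC)CCCCCCC=C
F9 | step 8 | (3S)-3-[(2-methoxypropan-2-yl)peroxy]-3-methylundec-10-enal | O=CC[C@@](C)(OOC(C)(C)OC)CCCCCCC=C
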